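The 1,2-dioxane ring (O1–O2–C3–C4–C5–C6) is disconnected between its two adjacent methylenes C4 and C5, each of which sits next to a peroxide-bearing carbon (secondary C3, quaternary C6). The precursor is an acyclic diallylic dialkyl peroxide in which O1–O2 acts as the tether and C2, C3 and C6 are already fixed by a syn-aldol reaction and two invertive C–O bond formations. Ring-closing metathesis joins C4 and C5 as a 3,6-dihydro-1,2-dioxine without touching a stereocentre or the O–O bond; diimide then saturates the ring, and the hydroxylated enone side chain is attached last.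

Key step: step 9

Remark: ring atoms are numbered O1, O2, C3, C4, C5, C6 as above, C2 is the propionate α-carbon and C7–C9 are the first three side-chain carbons on C6; peroxidic intermediates are assumed to be handled cold, on small scale.

Step 1
Reactants: 1 (4S)-4-benzyl-3-propanoyl-1,3-oxazolidin-2-one; 2 acrolein
Product: 4 (4S)-4-benzyl-3-[(2S,3R)-3-hydroxy-2-methylpent-4-enoyl]-1,3-oxazolidin-2-one, via boron Z-enolate 3 (not isolated)
Conditions: Bu2BOTf, i-Pr2NEt, CH2Cl2, −78 to 0 °C; then 2, −78 to 0 °C; pH 7 buffer, MeOH, 30% H2O2 work-up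
Reagents that add atoms: dibutylboron triflate CCCCB(CCCC)OS(=O)(=O)C(F)(F)F (boron group present in 3 only)
Why: Evans syn-aldol reaction, in which the boron Z-enolate 3 adds to acrolein through a closed chair transition state whose enolate face is dictated by the benzyl group of the auxiliary, which should set C2 as S and C3 as R (2,3-syn).

Step 2
Reactants: 4 (4S)-4-benzyl-3-[(2S,3R)-3-hydroxy-2-methylpent-4-enoyl]-1,3-oxazolidin-2-one
Product: 5 methyl (2S,3R)-3-hydroxy-2-methylpent-4-enoate
Conditions: NaOMe, MeOH, 0 °C, short contact; AcOH quench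
Reagents that add atoms: sodium methoxide [Na+].[O-]C
Why: Methoxide transesterification at the more electrophilic exocyclic imide carbonyl should release the methyl ester and the auxiliary without disturbing C2 or C3.

Step 3
Reactants: 5 methyl (2S,3R)-3-hydroxy-2-methylpent-4-enoate
Product: 7 methyl (2S,3S)-3-hydroperoxy-2-methylpent-4-enoate, via allylic triflate 6 (not isolated)
Conditions: Tf2O, 2,6-di-tert-butylpyridine, CH2Cl2, −78 °C; then anhydrous H2O2 in Et2O (large excess), −78 to −20 °C
Reagents that add atoms: trifluoromethanesulfonic anhydride O=S(=O)(OS(=O)(=O)C(F)(F)F)C(F)(F)F (triflyl group present in 6 only); hydrogen peroxide OO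
Why: SN2 displacement of a secondary sulfonate by hydrogen peroxide, in which neutral H2O2 should attack triflate 6 (its ionisation retarded by the neighbouring ester-bearing carbon) from the back side, inverting C3 from R to S to give the 2,3-anti hydroperoxide without the base that would eliminate a β-sulfonyloxy ester.

Step 4
Reactants: 8 geraniol
Product: 9 (2R,3R)-2,3-epoxygeraniol
Conditions: Ti(OiPr)4 (cat.), D-(−)-diethyl tartrate (cat.), t-BuOOH, 4 Å molecular sieves, CH2Cl2, −20 °C
Reagents that add atoms: tert-butyl hydroperoxide CC(C)(C)OO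
Why: Sharpless asymmetric epoxidation, in which the titanium tartrate complex delivers the peroxide oxygen to one face of the allylic alcohol, so that D-(−)-tartrate should give the (2R,3R)-epoxide whose tertiary carbon becomes C6.

Step 5
Reactants: 7 methyl (2S,3S)-3-hydroperoxy-2-methylpent-4-enoate; 9 (2R,3R)-2,3-epoxygeraniol
Product: 10 methyl (2S,3S)-3-{[(2R,3S)-1,2-dihydroxy-3,7-dimethyloct-6-en-3-yl]peroxy}-2-methylpent-4-enoate
Conditions: H3PMo12O40 (cat.), Et2O, 0 °C to rt, 9 in excess
Reagents that add atoms: none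
Why: Acid-catalysed ring opening of an epoxide by a hydroperoxide (perhydrolysis-type reaction), in which the OOH oxygen of 7 should attack the activated trisubstituted epoxide at its tertiary, most cation-stabilising carbon from the back side, so that the O2–O1–C6 linkage is made with inversion and C6 receives the configuration of the target.

Step 6
Reactants: 10 methyl (2S,3S)-3-{[(2R,3S)-1,2-dihydroxy-3,7-dimethyloct-6-en-3-yl]peroxy}-2-methylpent-4-enoate
Product: 11 methyl (2S,3S)-3-{[(2S)-2,6-dimethyl-1-oxohept-5-en-2-yl]peroxy}-2-methylpent-4-enoate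
Conditions: NaIO4, THF/H2O, 0 °C to rt
Reagents that add atoms: none
Why: Periodate glycol cleavage (Malaprade reaction) should excise the former C1 of geraniol and leave a non-enolisable α-peroxy aldehyde at C5, the dialkyl peroxide and the alkenes being inert to NaIO4.

Step 7
Reactants: 11 methyl (2S,3S)-3-{[(2S)-2,6-dimethyl-1-oxohept-5-en-2-yl]peroxy}-2-methylpent-4-enoate
Product: 12 methyl (2S,3S)-3-{[(3S)-3,7-dimethylocta-1,6-dien-3-yl]peroxy}-2-methylpent-4-enoate
Conditions: Ph3PCH3Br, KN(SiMe3)2, THF, −78 to 0 °C, ylide in slight excess only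
Reagents that add atoms: methyltriphenylphosphonium bromide C[P+](c1ccccc1)(c1ccccc1)c1ccccc1.[Br-]
Why: Wittig methylenation, in which the unstabilised ylide should add to the aldehyde much faster than it deprotonates the α-carbon of the β-peroxy ester, turning C5 into the vinyl CH needed for ring closure.

Step 8
Reactants: 12 methyl (2S,3S)-3-{[(3S)-3,7-dimethylocta-1,6-dien-3-yl]peroxy}-2-methylpent-4-enoate
Product: 13 methyl (2S,3S)-2-methyl-3-{[(3S)-3-methyl-6-oxohex-1-en-3-yl]peroxy}pent-4-enoate
Conditions: O3, pyridine, CH2Cl2, −78 °C, Sudan Red 7B as end-point indicator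
Reagents that add atoms: ozone [O-][O+]=O
Why: Chemoselective ozonolysis in its pyridine-mediated reductive variant, in which ozone should consume the electron-rich trisubstituted alkene well before the two vinyl groups deactivated by allylic peroxide oxygens, while pyridine converts the carbonyl oxide to the C9 aldehyde so that no O–O-cleaving reductant is needed.

Step 9
Reactants: 13 methyl (2S,3S)-2-methyl-3-{[(3S)-3-methyl-6-oxohex-1-en-3-yl]peroxy}pent-4-enoate
Product: 14 methyl (2S)-2-[(3S,6S)-6-methyl-6-(3-oxopropyl)-3,6-dihydro-1,2-dioxin-3-yl]propanoate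
Conditions: second-generation Grubbs catalyst (H2IMes)(PCy3)Cl2Ru=CHPh (cat.), CH2Cl2, high dilution, 40 °C
Reagents that add atoms: none
Why: Alkene metathesis by the [2+2]/retro-[2+2] metallacyclobutane mechanism: the ruthenium alkylidene should load on the less hindered C3 vinyl group, add intramolecularly to the vinyl group on quaternary C6 and release ethene, which forms the C4=C5 bond. The closest known reaction type is the ring-closing metathesis of dienes whose allylic carbons are linked through a heteroatom tether, including allylic dialkyl peroxides, whose O–O bond tolerates ruthenium alkylidenes. The six-membered 3,6-dihydro-1,2-dioxine ring is closed by joining the two internal alkene carbons C4 and C5 with O1–O2 as the tether, the geminal substitution at C6 favouring the folded conformer. No new stereocentre is formed (the ring alkene can only be cis), and C2, C3 and C6 take no part in the bond changes, so their configurations are carried through unchanged. The step needs ring closure to outrun oligomerisation and the catalyst to ignore the aldehyde and the peroxide; high dilution, the absence of any other alkene after step 8 and the neutral conditions, under which the base-sensitive allylic peroxide is stable, should secure this.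

Step 10
Reactants: 14 methyl (2S)-2-[(3S,6S)-6-methyl-6-(3-oxopropyl)-3,6-dihydro-1,2-dioxin-3-yl]propanoate
Product: 15 methyl (2S)-2-[(3S,6R)-6-methyl-6-(3-oxopropyl)-1,2-dioxan-3-yl]propanoate
Conditions: KO2C–N=N–CO2K, AcOH, CH2Cl2/MeOH, 0 °C to rt
Reagents that add atoms: none
Why: Diimide reduction, in which HN=NH generated in situ transfers two hydrogens in a concerted syn manner to the cis ring alkene and should leave the O–O bond, the aldehyde and the ester untouched, as catalytic hydrogenation would not.

Step 11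
Reactants: 16 methyl hex-5-ynoate
Product: 17 methyl 5-iodohex-5-enoate
Conditions: Me3SiCl, NaI, H2O, MeCN, rt
Reagents that add atoms: sodium iodide [Na+].[I-]
Why: Markovnikov hydroiodination of a terminal alkyne by HI generated in situ should stop at the 2-iodo-1-alkene and leave the ester untouched.

Step 12
Reactants: 17 methyl 5-iodohex-5-enoate
Product: 19 6-iodo-2-methylhept-6-en-2-ol, via methyl ketone 18 (not isolated)
Conditions: MeMgBr (2.5 equiv), THF, 0 °C to rt; aqueous NH4Cl work-up
Reagents that add atoms: methylmagnesium bromide C[Mg]Br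
Why: Double Grignard addition to an ester through ketone 18 should give the tertiary alcohol, the alkenyl iodide being inert to MeMgBr without a catalyst.

Step 13
Reactants: 15 methyl (2S)-2-[(3S,6R)-6-methyl-6-(3-oxopropyl)-1,2-dioxan-3-yl]propanoate; 19 6-iodo-2-methylhept-6-en-2-ol
Product: 22 methyl (2S)-2-[(3S,6S)-6-(3,8-dihydroxy-8-methyl-4-methylidenenonyl)-6-methyl-1,2-dioxan-3-yl]propanoate (both carbinol epimers), via dilithio species 20 (not isolated), via alkenylcerium reagent 21 (not isolated)
Conditions: 19, t-BuLi (3.1 equiv), Et2O, −78 °C; CeCl3, THF, −78 °C; then 15, −78 °C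
Reagents that add atoms: tert-butyllithium [Li]C(C)(C)C (lithium present in 20 and 21 only); cerium trichloride Cl[Ce](Cl)Cl (cerium present in 21 only)
Why: Iodine–lithium exchange, transmetalation to cerium and carbonyl 1,2-addition, in which the weakly basic, oxophilic alkenylcerium reagent should add to the aldehyde at −78 °C far faster than it attacks the methyl ester or the dialkyl peroxide, the new carbinol centre being left uncontrolled because it is oxidised next.

Step 14
Reactants: 22 methyl (2S)-2-[(3S,6S)-6-(3,8-dihydroxy-8-methyl-4-methylidenenonyl)-6-methyl-1,2-dioxan-3-yl]propanoate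
Product: 23 aikupikoxide D
Conditions: Dess–Martin periodinane, NaHCO3, CH2Cl2, 0 °C to rt
Reagents that add atoms: none
Why: Dess–Martin oxidation of the secondary allylic alcohol under buffered, non-basic conditions should give the α-methylene ketone, the tertiary alcohol being unoxidisable and the peroxide inert to the hypervalent iodine reagent.

Compound list
1 | (4S)-4-benzyl-3-propanoyl-1,3-oxazolidin-2-one | CCC(=O)N1[C@@H](Cc2ccccc2)COC1=O | starting material
2 | acrolein (prop-2-enal) | C=CC=O | starting material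
3 | (4S)-4-benzyl-3-{(1Z)-1-[(dibutylboranyl)oxy]prop-1-en-1-yl}-1,3-oxazolidin-2-one (boron Z-enolate) | C/C=C(\OB(CCCC)CCCC)N1[C@@H](Cc2ccccc2)COC1=O | intermediate
4 | (4S)-4-benzyl-3-[(2S,3R)-3-hydroxy-2-methylpent-4-enoyl]-1,3-oxazolidin-2-one | C=C[C@@H](O)[C@H](C)C(=O)N1[C@@H](Cc2ccccc2)COC1=O | intermediate
5 | methyl (2S,3R)-3-hydroxy-2-methylpent-4-enoate | C=C[C@@H](O)[C@H](C)C(=O)OC | intermediate
6 | methyl (2S,3R)-2-methyl-3-{[(trifluoromethyl)sulfonyl]oxy}pent-4-enoate | C=C[C@@H](OS(=O)(=O)C(F)(F)F)[C@H](C)C(=O)OC | intermediate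
7 | methyl (2S,3S)-3-hydroperoxy-2-methylpent-4-enoate | C=C[C@H](OO)[C@H](C)C(=O)OC | intermediate
8 | geraniol, (2E)-3,7-dimethylocta-2,6-dien-1-ol | CC(C)=CCC/C(C)=C/CO | starting material
9 | (2R,3R)-2,3-epoxygeraniol, [(2R,3R)-3-methyl-3-(4-methylpent-3-en-1-yl)oxiran-2-yl]methanol | CC(C)=CCC[C@@]1(C)O[C@@H]1CO | intermediate
10 | methyl (2S,3S)-3-{[(2R,3S)-1,2-dihydroxy-3,7-dimethyloct-6-en-3-yl]peroxy}-2-methylpent-4-enoate | CC(C)=CCC[C@](C)(OO[C@@H](C=C)[C@H](C)C(=O)OC)[C@H](O)CO | intermediate
11 | methyl (2S,3S)-3-{[(2S)-2,6-dimethyl-1-oxohept-5-en-2-yl]peroxy}-2-methylpent-4-enoate | CC(C)=CCC[C@](C)(OO[C@@H](C=C)[C@H](C)C(=O)OC)C=O | intermediate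
12 | methyl (2S,3S)-3-{[(3S)-3,7-dimethylocta-1,6-dien-3-yl]peroxy}-2-methylpent-4-enoate | CC(C)=CCC[C@](C)(OO[C@@H](C=C)[C@H](C)C(=O)OC)C=C | intermediate
13 | methyl (2S,3S)-2-methyl-3-{[(3S)-3-methyl-6-oxohex-1-en-3-yl]peroxy}pent-4-enoate | O=CCC[C@](C)(OO[C@@H](C=C)[C@H](C)C(=O)OC)C=C | intermediate
14 | methyl (2S)-2-[(3S,6S)-6-methyl-6-(3-oxopropyl)-3,6-dihydro-1,2-dioxin-3-yl]propanoate | O=CCC[C@@]1(C)C=C[C@@H]([C@H](C)C(=O)OC)OO1 | intermediate
15 | methyl (2S)-2-[(3S,6R)-6-methyl-6-(3-oxopropyl)-1,2-dioxan-3-yl]propanoate | O=CCC[C@@]1(C)CC[C@@H]([C@H](C)C(=O)OC)OO1 | intermediate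
16 | methyl hex-5-ynoate | C#CCCCC(=O)OC | starting material
17 | methyl 5-iodohex-5-enoate | C=C(I)CCCC(=O)OC | intermediate
18 | 6-iodohept-6-en-2-one | C=C(I)CCCC(C)=O | intermediate
19 | 6-iodo-2-methylhept-6-en-2-ol | C=C(I)CCCC(C)(C)O | intermediate
20 | lithium 6-lithio-2-methylhept-6-en-2-olate | [Li]C(=C)CCCC(C)(C)O[Li] | intermediate
21 | lithium 6-(dichlorocerio)-2-methylhept-6-en-2-olate | Cl[Ce](Cl)C(=C)CCCC(C)(C)O[Li] | intermediate
22 | methyl (2S)-2-[(3S,6S)-6-(3,8-dihydroxy-8-methyl-4-methylidenenonyl)-6-methyl-1,2-dioxan-3-yl]propanoate (both carbinol epimers) | C=C(CCCC(C)(C)O)C(O)CC[C@@]1(C)CC[C@@H]([C@H](C)C(=O)OC)OO1 | intermediate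
23 | aikupikoxide D, methyl (2S)-2-[(3S,6R)-6-(8-hydroxy-8-methyl-4-methylidene-3-oxononyl)-6-methyl-1,2-dioxan-3-yl]propanoate | C=C(CCCC(C)(C)O)C(=O)CC[C@@]1(C)CC[C@@H]([C@H](C)C(=O)OC)OO1 | target

Total step count: 14. Longest linear sequence: 11 steps (steps 1, 2, 3, 5, 6, 7, 8, 9, 10, 13, 14).

Steps most likely to fail

Step 3. The secondary allylic triflate 6 may ionise, be attacked at its vinyl terminus (allylic transposition) or lose triflic acid to the dienoate. The hydroperoxide would then form with eroded configuration, as the primary regioisomer, or not at all. The fallback takes the ester out of the displacement so that the classical basic H2O2 substitution of a mesylate can be used; it sets out from 4 and comes back at 12. Reductive removal of the auxiliary from 4 (LiBH4, MeOH, THF) should give (2R,3R)-2-methylpent-4-ene-1,3-diol F1. Its primary hydroxyl is silylated (t-BuPh2SiCl, imidazole) to the silyl ether F2, mesylation (MeSO2Cl, Et3N) gives the allylic mesylate F3, and H2O2/KOH in MeOH should displace it with inversion to the silyl-protected hydroperoxide F4. F4 is united with 9 as in step 5 to give the peroxy diol F5, cleaved with NaIO4 to the α-peroxy aldehyde F6 and methylenated to the triene silyl ether F7. HF·pyridine frees the primary alcohol F8, CrO3/H2SO4 in acetone oxidises it to the carboxylic acid F9, and Me3SiCHN2 in MeOH/toluene gives 12.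

Step 5. The secondary hydroperoxide 7 is a weaker nucleophile than H2O2. Acid-induced rearrangement or oligomerisation of the epoxide, acid-induced fragmentation or peroxylactonisation of 7, oxygen transfer from 7 to the trisubstituted alkene at molybdenum, or partial loss of inversion at the tertiary carbon may therefore take over. The fallback exchanges the roles of the two partners; it sets out from 9 and comes back at 10. Silylation of 9 (t-BuPh2SiCl, imidazole) gives the epoxy silyl ether F10. This is opened at the tertiary carbon with ethereal H2O2 and catalytic H3PMo12O40 (the established perhydrolysis, with inversion) to the tertiary hydroperoxide F11. Alkylation of the OOH group of F11 with triflate 6 (made from 5 as in step 3; 2,6-di-tert-butylpyridine, CH2Cl2, −78 to −20 °C), with inversion at C3, gives the silyl-protected peroxide F12, and HF·pyridine removes the silyl group to give 10.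

Step 9. Loading of the catalyst on the hindered vinyl group at quaternary C6, and closure onto it, may be slow. Cross-metathesis oligomers through the exposed C3 vinyl group, or decay of the ruthenium alkylidene in contact with the allylic peroxide, could then compete. The fallback is a relay ring-closing metathesis that still closes the ring at C4–C5; it sets out from 11 and comes back at 14. Wittig reaction of 11 with the ylide from (hex-5-en-1-yl)triphenylphosphonium bromide and KN(SiMe3)2 gives the Z-alkene with a relay arm F13. mCPBA should epoxidise only the trisubstituted alkene, to the epoxide F14, and H5IO6 cleaves it to the relay aldehyde F15. With the same catalyst the alkylidene forms on the unhindered terminal alkene of the arm, expels cyclopentene to place the carbene on C5, and closes onto the C3 vinyl group to give 14.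

Further compounds
F1 | step 3 | (2R,3R)-2-methylpent-4-ene-1,3-diol | C=C[C@@H](O)[C@H](C)CO
F2 | step 3 | (2R,3R)-1-[(tert-butyldiphenylsilyl)oxy]-2-methylpent-4-en-3-ol | C=C[C@@H](O)[C@H](C)CO[Si](c1ccccc1)(c1ccccc1)C(C)(C)C
F3 | step 3 | (2R,3R)-1-[(tert-butyldiphenylsilyl)oxy]-2-methylpent-4-en-3-yl methanesulfonate | C=C[C@@H](OS(C)(=O)=O)[C@H](C)CO[Si](c1ccccc1)(c1ccccc1)C(C)(C)C
F4 | step 3 | tert-butyl{[(2R,3S)-3-hydroperoxy-2-methylpent-4-en-1-yl]oxy}diphenylsilane | C=C[C@H](OO)[C@H](C)CO[Si](c1ccccc1)(c1ccccc1)C(C)(C)C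
F5 | step 3 | (2R,3S)-3-{[(3S,4R)-5-[(tert-butyldiphenylsilyl)oxy]-4-methylpent-1-en-3-yl]peroxy}-3,7-dimethyloct-6-ene-1,2-diol | CC(C)=CCC[C@](C)(OO[C@@H](C=C)[C@H](C)CO[Si](c1ccccc1)(c1ccccc1)C(C)(C)C)[C@H](O)CO
F6 | step 3 | (2S)-2-{[(3S,4R)-5-[(tert-butyldiphenylsilyl)oxy]-4-methylpent-1-en-3-yl]peroxy}-2,6-dimethylhept-5-enal | CC(C)=CCC[C@](C)(OO[C@@H](C=C)[C@H](C)CO[Si](c1ccccc1)(c1ccccc1)C(C)(C)C)C=O
F7 | step 3 | tert-butyl{[(2R,3S)-3-{[(3S)-3,7-dimethylocta-1,6-dien-3-yl]peroxy}-2-methylpent-4-en-1-yl]oxy}diphenylsilane | CC(C)=CCC[C@](C)(OO[C@@H](C=C)[C@H](C)CO[Si](c1ccccc1)(c1ccccc1)C(C)(C)C)C=C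
F8 | step 3 | (2R,3S)-3-{[(3S)-3,7-dimethylocta-1,6-dien-3-yl]peroxy}-2-methylpent-4-en-1-ol | CC(C)=CCC[C@](C)(OO[C@@H](C=C)[C@H](C)CO)C=C
F9 | step 3 | (2S,3S)-3-{[(3S)-3,7-dimethylocta-1,6-dien-3-yl]peroxy}-2-methylpent-4-enoic acid | CC(C)=CCC[C@](C)(OO[C@@H](C=C)[C@H](C)C(=O)O)C=C
F10 | step 5 | tert-butyl{[(2R,3R)-3-methyl-3-(4-methylpent-3-en-1-yl)oxiran-2-yl]methoxy}diphenylsilane | CC(C)=CCC[C@@]1(C)O[C@@H]1CO[Si](c1ccccc1)(c1ccccc1)C(C)(C)C
F11 | step 5 | (2R,3S)-1-[(tert-butyldiphenylsilyl)oxy]-3-hydroperoxy-3,7-dimethyloct-6-en-2-ol | CC(C)=CCC[C@](C)(OO)[C@H](O)CO[Si](c1ccccc1)(c1ccccc1)C(C)(C)C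
F12 | step 5 | methyl (2S,3S)-3-{[(2R,3S)-1-[(tert-butyldiphenylsilyl)oxy]-2-hydroxy-3,7-dimethyloct-6-en-3-yl]peroxy}-2-methylpent-4-enoate | CC(C)=CCC[C@](C)(OO[C@@H](C=C)[C@H](C)C(=O)OC)[C@H](O)CO[Si](c1ccccc1)(c1ccccc1)C(C)(C)C
F13 | step 9 | methyl (2S,3S)-3-{[(6Z,8S)-8,12-dimethyltrideca-1,6,11-trien-8-yl]peroxy}-2-methylpent-4-enoate | CC(C)=CCC[C@](C)(OO[C@@H](C=C)[C@H](C)C(=O)OC)/C=C\CCCC=C
F14 | step 9 | methyl (2S,3S)-3-{[(3S,4Z)-1-(3,3-dimethyloxiran-2-yl)-3-methyldeca-4,9-dien-3-yl]peroxy}-2-methylpent-4-enoate | CC1(C)OC1CC[C@](C)(OO[C@@H](C=C)[C@H](C)C(=O)OC)/C=C\CCCC=C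
F15 | step 9 | methyl (2S,3S)-2-methyl-3-{[(4S,5Z)-4-methyl-1-oxoundeca-5,10-dien-4-yl]peroxy}pent-4-enoate | O=CCC[C@](C)(OO[C@@H](C=C)[C@H](C)C(=O)OC)/C=C\CCCC=C
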